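I read the rate first.

the same everywhere: electrophile 0.50 M
- north-east: free base 2 equiv; protic impurity 0.25 M; solid nucleophile 1.5 equiv; the very flask that is asked about, followed so far
- south: free base 2 equiv; protic impurity 0.25 M; solid nucleophile 1 equiv; run made earlier
- flask: free base 2.00 equiv; protic impurity 0.250 M; solid nucleophile 1.50 equiv; time 20 h

- north-east (time / h: electrophile / %, product / %): 0.833: 99.2, 1.4; 1.33: 98.0, 1.8; 2.00: 96.9, 3.4; 4.00: 93.4, 7.0; 6.00: 88.3, 11.2; 10.0: 79.7, 20.1
- south (time / h: electrophile / %, product / %): 1.33: 98.3, 1.7; 4.00: 92.6, 6.8; 8.00: 83.9, 15.3; 10.0: 80.2, 20.2; 15.0: 69.0, 31.7; 20.0: 57.4, 42.9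

(each reading ± 0.3 percentage points)

* part of the electrophile that has reacted at 20 h
* share of free nucleophile in free nucleophile and protonated nucleophile together, at 20 h

- given per volume of solution although it is solid: solid nucleophile
- steps that have been proposed: electrophile + nucleophile -> acid set free + product; nucleophile + acid set free <-> protonated nucleophile; acid set free + free base <-> salt of the base; nucleophile + protic impurity -> quenched reagent; solid nucleophile <-> nucleophile
- at the start none of the solid nucleophile is in solution
- the earlier runs do not show how much of nucleophile is bound; that part of a forecast is a guess

At 10.0 h the north-east run held 20.1% product and the south run 20.2%, equal within the scatter, though their solid charges differed. So I carried one quantity from the south run between 10.0 h and 20.0 h: the molar product rate, 0.0113 M h⁻¹. The equal readings proved nothing for the later hours, so it was my assumption that the north-east flask would keep to the south run's rate up to 20 h.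

I solved that flask at two ends. Zero order in electrophile, with the molar rate held constant from 10.0 h, gave 42.8%. Pseudo-first-order, with c(nucleophile) constant, repeated the south run's ratio of electrophile over the same hours and gave 43.0%. An order in between lands between them, so I committed to that narrow range. The runs showed nothing of the bound share, so I gave no figure for fr.

The forecast gave 44% for c, higher than my upper end, and 75% for fr, in its words: “most nucleophile probably stays free”.

The simulation gave 42.8% and 17.0%.

    electrophile + nucleophile → acid set free + product (k = 0.0260 M⁻¹ min⁻¹)
    nucleophile + acid set free ⇌ protonated nucleophile, settled at all times (K = 7600 M⁻¹)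
    acid set free + free base ⇌ salt of the base (K = 480 M⁻¹, k = 0.230 M⁻¹ min⁻¹)
    nucleophile + protic impurity → quenched reagent (k = 0.0350 M⁻¹ min⁻¹)
    solid nucleophile ⇌ nucleophile, rate k5*(cs5 - [nucleophile]) while solid is left; crystals form when [nucleophile] > cs5 (solubility = 0.260 M, k = 0.00170 min⁻¹)

The forecast's fr stood 58 percentage points too high, and the flask's share had fallen from 49.6% at 2.00 h. The flask had not come to rest at 20 h: at 200 h c reached 94.0%, its solid nucleophile stood at 0% of charge, and its salt of the base had risen from 0.0909 M to 0.435 M. For the neighbour with 0.30 M electrophile, the constant molar rate gives 75.3% and the pseudo-first-order end stays at 43.0%. The simulated c there was 52.4%, lower than the first and higher than the second.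

Readings and results were generated by integration with made-up constants.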